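The plan rests on cutting ring C of the dihydroflavonol at O1–C2 and C3–C4: the atoms O1, C8a, C4a and C4, fused to ring A, are seen as an alkoxy ortho-quinone methide (four-atom heterodiene) and C2–C3 as an (E)-enol acetate. One chiral-acid-catalysed inverse-demand hetero-Diels–Alder addition closes the pyran ring, makes both skeletal bonds and sets C2, C3 and C4, with C4 already at the aldehyde oxidation level. The diene precursor is a free-phenol salicylaldehyde dimethyl acetal carrying OMe, geranyl and OMOM groups, unmasked by fluoride just before use; the dienophile is a geometrically pure 4-(methoxymethoxy)styryl acetate.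

Key step: step 10

Remark: geranyl means (2E)-3,7-dimethylocta-2,6-dien-1-yl; the antipode of the chiral acid that leads to the (2R,3S) series cannot be assigned in advance and is to be fixed by a pilot run; the C4 configuration of the cycloadduct is drawn all-trans, and either C4 epimer would serve because C4 becomes the carbonyl carbon.

Step 1
Reactants: 1 2,4-dihydroxy-6-methoxybenzaldehyde
Product: 2 2-hydroxy-6-methoxy-4-(methoxymethoxy)benzaldehyde
Conditions: MOMCl (1.05 equiv), iPr2NEt, CH2Cl2, 0 °C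
Reagents that add atoms: chloromethyl methyl ether (MOMCl), COCCl
Why: Chemoselective O-alkylation (MOM protection): the 4-OH, para to the formyl group and not hydrogen-bonded, is the more acidic and accessible phenol, while the 2-OH stays chelated to the aldehyde.

Step 2
Reactants: 2 2-hydroxy-6-methoxy-4-(methoxymethoxy)benzaldehyde
Product: 3 2-methoxy-4-(methoxymethoxy)-6-[(triisopropylsilyl)oxy]benzaldehyde
Conditions: TIPSOTf, 2,6-lutidine, CH2Cl2, 0 °C → rt
Reagents that add atoms: triisopropylsilyl trifluoromethanesulfonate (TIPSOTf), CC(C)[Si](OS(=O)(=O)C(F)(F)F)(C(C)C)C(C)C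
Why: Silyl ether formation: the reactive silyl triflate overcomes the hydrogen bond of the chelated phenol, and the bulky, non-coordinating TIPS ether later blocks lithiation beside it and is removable by fluoride.

Step 3
Reactants: 3 2-methoxy-4-(methoxymethoxy)-6-[(triisopropylsilyl)oxy]benzaldehyde
Product: 4 [2-(dimethoxymethyl)-3-methoxy-5-(methoxymethoxy)phenoxy]triisopropylsilane
Conditions: HC(OMe)3 (5 equiv), pyridinium p-toluenesulfonate (PPTS, 5 mol %), MeOH, rt; Et3N quench
Reagents that add atoms: trimethyl orthoformate, COC(OC)OC; methanol, CO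
Why: Acid-catalysed acetalisation driven by the orthoformate as water scavenger: the oxocarbenium ion of this electron-rich aldehyde forms easily, the weak acid spares the MOM and TIPS ethers, and with the phenol silylated no quinone methide pathway is open.

Step 4
Reactants: 4 [2-(dimethoxymethyl)-3-methoxy-5-(methoxymethoxy)phenoxy]triisopropylsilane, 5 geranyl bromide
Product: 7 {2-(dimethoxymethyl)-4-[(2E)-3,7-dimethylocta-2,6-dien-1-yl]-3-methoxy-5-(methoxymethoxy)phenoxy}triisopropylsilane, via aryllithium 6 (not isolated)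
Conditions: n-BuLi, THF, 0 °C; then CuBr·SMe2 (10 mol %), 5, −78 → 0 °C
Reagents that add atoms: none
Why: Directed ortho-metalation followed by copper-catalysed SN2 allylation: OMOM and the neighbouring OMe together direct lithiation to the carbon between them while OTIPS shields the other ortho site, and the aryl nucleophile attacks the primary carbon of geranyl bromide so that the (2E) geometry is carried over unchanged.

Step 5
Reactants: 7 {2-(dimethoxymethyl)-4-[(2E)-3,7-dimethylocta-2,6-dien-1-yl]-3-methoxy-5-(methoxymethoxy)phenoxy}triisopropylsilane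
Product: 8 2-(dimethoxymethyl)-4-[(2E)-3,7-dimethylocta-2,6-dien-1-yl]-3-methoxy-5-(methoxymethoxy)phenol
Conditions: TBAF (1.05 equiv), THF, −20 °C; aq. NaHCO3; used at once
Reagents that add atoms: none
Why: Fluoride-induced desilylation frees the phenol under non-acidic conditions, so the acid-labile dimethyl acetal and the MOM ether should survive and the sensitive phenol acetal never meets acid before the cycloaddition.

Step 6
Reactants: 9 4-hydroxybenzaldehyde
Product: 10 4-(methoxymethoxy)benzaldehyde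
Conditions: MOMCl, iPr2NEt, CH2Cl2, 0 °C → rt
Reagents that add atoms: chloromethyl methyl ether (MOMCl), COCCl
Why: Standard O-alkylation of a phenol with the reactive α-chloro ether (MOM protection), which keeps the para oxygen a strong donor for the later cycloaddition.

Step 7
Reactants: 10 4-(methoxymethoxy)benzaldehyde, 11 bis(pinacolato)diborylmethane
Product: 13 2-{(E)-2-[4-(methoxymethoxy)phenyl]ethenyl}-4,4,5,5-tetramethyl-1,3,2-dioxaborolane, via lithiated diborylmethane 12 (not isolated)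
Conditions: 11, lithium 2,2,6,6-tetramethylpiperidide, THF, 0 °C; then 10, −78 °C → rt
Reagents that add atoms: none
Why: Boron–Wittig olefination: the α-lithiated gem-diboronate adds to the aldehyde and syn B–O elimination should give the trans-alkenyl boronate, aryl and Bpin lying anti in the elimination.

Step 8
Reactants: 13 2-{(E)-2-[4-(methoxymethoxy)phenyl]ethenyl}-4,4,5,5-tetramethyl-1,3,2-dioxaborolane
Product: 14 potassium trifluoro{(E)-2-[4-(methoxymethoxy)phenyl]ethenyl}borate
Conditions: KHF2 (aq.), MeOH, rt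
Reagents that add atoms: potassium hydrogen difluoride, [K+].[F-].F
Why: Ligand exchange at boron (boronate to trifluoroborate) leaves the alkene geometry untouched and gives a crystalline salt, and the aryl MOM ether tolerates the brief, weakly acidic treatment.

Step 9
Reactants: 14 potassium trifluoro{(E)-2-[4-(methoxymethoxy)phenyl]ethenyl}borate
Product: 15 (E)-2-[4-(methoxymethoxy)phenyl]ethenyl acetate
Conditions: AcOH, CuBr (10 mol %), 4-(dimethylamino)pyridine (DMAP, 20 mol %), 4 Å MS, O2 (1 atm), MeCN, 60 °C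
Reagents that add atoms: acetic acid, CC(=O)O
Why: Copper-catalysed oxidative C–O coupling of an alkenyltrifluoroborate with a carboxylic acid (Chan–Lam-type enol ester synthesis) proceeds with retention of alkene geometry, so the (E) boron compound should give the (E) enol acetate free of the (Z) isomer.

Step 10
Reactants: 8 2-(dimethoxymethyl)-4-[(2E)-3,7-dimethylocta-2,6-dien-1-yl]-3-methoxy-5-(methoxymethoxy)phenol, 15 (E)-2-[4-(methoxymethoxy)phenyl]ethenyl acetate
Product: 17 (2R,3S,4R)-6-[(2E)-3,7-dimethylocta-2,6-dien-1-yl]-4,5-dimethoxy-7-(methoxymethoxy)-2-[4-(methoxymethoxy)phenyl]-3,4-dihydro-2H-chromen-3-yl acetate, via methoxy ortho-quinone methide 16 (not isolated)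
Conditions: 3,3'-bis(2,4,6-triisopropylphenyl)-1,1'-binaphthyl-2,2'-diyl hydrogen phosphate (TRIP, 10 mol %, enantiomer as required for 17), 15 (1.5 equiv), 5 Å MS, PhMe, −20 °C
Reagents that add atoms: none
Why: Proposed new method: the chiral phosphoric acid removes methanol from the acetal of 8 to give the 4-methoxy ortho-quinone methide 16, held to the phosphate through the phenolic O–H; the acetoxy-bearing carbon of 15 then attacks the exocyclic carbon (C3–C4) while the phenolic oxygen collapses onto the developing 4-alkoxybenzyl cation (O1–C2), an asynchronous suprafacial inverse-demand hetero-Diels–Alder addition. The closest known reaction type is the Brønsted-acid-catalysed [4+2] of ortho-quinone methides, generated from salicylaldehyde acetals or ortho-hydroxybenzyl alcohols, with styrenes and anethole-type alkenes, including chiral-phosphoric-acid variants with activated alkenes; an enol ester as the two-carbon partner is the untested element. The pyran ring is closed by the cycloaddition itself, its second bond arising by collapse of the phenolic oxygen onto the benzylic cation within the ion pair. C2 and C3 should come out trans because the (E) geometry of 15 is transferred suprafacially; C4 depends on the methide geometry and the exo or endo placement of the acetoxy group and is erased in step 13; the absolute sense at C2 and C3 should follow from the face of 16 left open by the 3,3'-aryl groups of the bound catalyst. The step needs 2-aryl-3-acetoxy regiochemistry, which the 4-(methoxymethoxy)phenyl group secures by stabilising positive charge at C2 far better than the acetoxy group can at C3, and it needs a single alkene isomer, which step 9 supplies.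

Step 11
Reactants: 17 (2R,3S,4R)-6-[(2E)-3,7-dimethylocta-2,6-dien-1-yl]-4,5-dimethoxy-7-(methoxymethoxy)-2-[4-(methoxymethoxy)phenyl]-3,4-dihydro-2H-chromen-3-yl acetate
Product: 18 (2R,3S,4R)-6-[(2E)-3,7-dimethylocta-2,6-dien-1-yl]-4,5-dimethoxy-7-(methoxymethoxy)-2-[4-(methoxymethoxy)phenyl]-3,4-dihydro-2H-chromen-3-ol
Conditions: K2CO3 (0.3 equiv), MeOH, rt
Reagents that add atoms: none
Why: Base-catalysed transesterification (methanolysis of the acetate) is done while no carbonyl group is present, so C2 and C3 have no pathway to epimerise, and the MOM and methyl ethers are inert to base.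

Step 12
Reactants: 18 (2R,3S,4R)-6-[(2E)-3,7-dimethylocta-2,6-dien-1-yl]-4,5-dimethoxy-7-(methoxymethoxy)-2-[4-(methoxymethoxy)phenyl]-3,4-dihydro-2H-chromen-3-ol
Product: 19 (2R,3S)-6-[(2E)-3,7-dimethylocta-2,6-dien-1-yl]-5-methoxy-7-(methoxymethoxy)-2-[4-(methoxymethoxy)phenyl]-3,4-dihydro-2H-chromene-3,4-diol (C4 epimers)
Conditions: PPTS (0.2 equiv), THF–H2O (4:1), 40 °C
Reagents that add atoms: water, O
Why: Acid-catalysed SN1 solvolysis: the C4 methyl ether ionises to a benzylic cation stabilised by O1 and the 5- and 7-oxygens of ring A and is captured by the large excess of water, PPTS being too weak to cleave the aryl MOM ethers or the C2–O1 bond; the C4 epimer mixture is of no consequence.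

Step 13
Reactants: 19 (2R,3S)-6-[(2E)-3,7-dimethylocta-2,6-dien-1-yl]-5-methoxy-7-(methoxymethoxy)-2-[4-(methoxymethoxy)phenyl]-3,4-dihydro-2H-chromene-3,4-diol (C4 epimers)
Product: 20 (2R,3R)-6-[(2E)-3,7-dimethylocta-2,6-dien-1-yl]-3-hydroxy-5-methoxy-7-(methoxymethoxy)-2-[4-(methoxymethoxy)phenyl]-2,3-dihydro-4H-chromen-4-one
Conditions: MnO2 (activated, 15 equiv), CH2Cl2, rt
Reagents that add atoms: none
Why: Chemoselective benzylic oxidation: activated MnO2 oxidises the C4 carbinol on the electron-rich ring A much faster than the unactivated C3 alcohol, and the neutral heterogeneous conditions leave C2, C3 and the geranyl alkenes untouched.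

Step 14
Reactants: 20 (2R,3R)-6-[(2E)-3,7-dimethylocta-2,6-dien-1-yl]-3-hydroxy-5-methoxy-7-(methoxymethoxy)-2-[4-(methoxymethoxy)phenyl]-2,3-dihydro-4H-chromen-4-one
Product: 21 (2R,3R)-6-[(2E)-3,7-dimethylocta-2,6-dien-1-yl]-3,7-dihydroxy-2-(4-hydroxyphenyl)-5-methoxy-2,3-dihydro-4H-chromen-4-one
Conditions: aq. HCl (3 M), MeOH, 45 °C, stopped at full conversion
Reagents that add atoms: none
Why: Acid-catalysed acetal exchange with methanol (MOM cleavage) frees both phenols; the 2,3-trans dihydroflavonol is the thermodynamically preferred diastereomer and is configurationally stable in acid, and short exposure should limit addition of the 7-OH to the geranyl alkene.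

Compound list
1 | 2,4-dihydroxy-6-methoxybenzaldehyde | COc1cc(O)cc(O)c1C=O | starting material
2 | 2-hydroxy-6-methoxy-4-(methoxymethoxy)benzaldehyde | COc1cc(OCOC)cc(O)c1C=O | intermediate
3 | 2-methoxy-4-(methoxymethoxy)-6-[(triisopropylsilyl)oxy]benzaldehyde | COc1cc(OCOC)cc(O[Si](C(C)C)(C(C)C)C(C)C)c1C=O | intermediate
4 | [2-(dimethoxymethyl)-3-methoxy-5-(methoxymethoxy)phenoxy]triisopropylsilane | COc1cc(OCOC)cc(O[Si](C(C)C)(C(C)C)C(C)C)c1C(OC)OC | intermediate
5 | geranyl bromide, (2E)-1-bromo-3,7-dimethylocta-2,6-diene | BrC/C=C(\C)CCC=C(C)C | starting material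
6 | {3-(dimethoxymethyl)-2-methoxy-6-(methoxymethoxy)-4-[(triisopropylsilyl)oxy]phenyl}lithium | [Li]c1c(OC)c(C(OC)OC)c(O[Si](C(C)C)(C(C)C)C(C)C)cc1OCOC | intermediate (not isolated)
7 | {2-(dimethoxymethyl)-4-[(2E)-3,7-dimethylocta-2,6-dien-1-yl]-3-methoxy-5-(methoxymethoxy)phenoxy}triisopropylsilane | COc1c(C/C=C(\C)CCC=C(C)C)c(OCOC)cc(O[Si](C(C)C)(C(C)C)C(C)C)c1C(OC)OC | intermediate
8 | 2-(dimethoxymethyl)-4-[(2E)-3,7-dimethylocta-2,6-dien-1-yl]-3-methoxy-5-(methoxymethoxy)phenol | COc1c(C/C=C(\C)CCC=C(C)C)c(OCOC)cc(O)c1C(OC)OC | intermediate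
9 | 4-hydroxybenzaldehyde | O=Cc1ccc(O)cc1 | starting material
10 | 4-(methoxymethoxy)benzaldehyde | COCOc1ccc(C=O)cc1 | intermediate
11 | bis(pinacolato)diborylmethane, 2,2'-methylenebis(4,4,5,5-tetramethyl-1,3,2-dioxaborolane) | CC1(C)OB(CB2OC(C)(C)C(C)(C)O2)OC1(C)C | starting material
12 | [bis(4,4,5,5-tetramethyl-1,3,2-dioxaborolan-2-yl)methyl]lithium | [Li]C(B1OC(C)(C)C(C)(C)O1)B1OC(C)(C)C(C)(C)O1 | intermediate (not isolated)
13 | 2-{(E)-2-[4-(methoxymethoxy)phenyl]ethenyl}-4,4,5,5-tetramethyl-1,3,2-dioxaborolane | COCOc1ccc(/C=C/B2OC(C)(C)C(C)(C)O2)cc1 | intermediate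
14 | potassium trifluoro{(E)-2-[4-(methoxymethoxy)phenyl]ethenyl}borate | COCOc1ccc(/C=C/[B-](F)(F)F)cc1.[K+] | intermediate
15 | (E)-2-[4-(methoxymethoxy)phenyl]ethenyl acetate | CC(=O)O/C=C/c1ccc(OCOC)cc1 | intermediate
16 | 4-[(2E)-3,7-dimethylocta-2,6-dien-1-yl]-5-methoxy-3-(methoxymethoxy)-6-(methoxymethylidene)cyclohexa-2,4-dien-1-one (exocyclic geometry not defined) | COC=C1C(=O)C=C(OCOC)C(C/C=C(\C)CCC=C(C)C)=C1OC | intermediate (not isolated)
17 | (2R,3S,4R)-6-[(2E)-3,7-dimethylocta-2,6-dien-1-yl]-4,5-dimethoxy-7-(methoxymethoxy)-2-[4-(methoxymethoxy)phenyl]-3,4-dihydro-2H-chromen-3-yl acetate | COc1c(C/C=C(\C)CCC=C(C)C)c(OCOC)cc2c1[C@@H](OC)[C@H](OC(C)=O)[C@@H](c1ccc(OCOC)cc1)O2 | intermediate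
18 | (2R,3S,4R)-6-[(2E)-3,7-dimethylocta-2,6-dien-1-yl]-4,5-dimethoxy-7-(methoxymethoxy)-2-[4-(methoxymethoxy)phenyl]-3,4-dihydro-2H-chromen-3-ol | COc1c(C/C=C(\C)CCC=C(C)C)c(OCOC)cc2c1[C@@H](OC)[C@H](O)[C@@H](c1ccc(OCOC)cc1)O2 | intermediate
19 | (2R,3S)-6-[(2E)-3,7-dimethylocta-2,6-dien-1-yl]-5-methoxy-7-(methoxymethoxy)-2-[4-(methoxymethoxy)phenyl]-3,4-dihydro-2H-chromene-3,4-diol (C4 epimers) | COc1c(C/C=C(\C)CCC=C(C)C)c(OCOC)cc2c1C(O)[C@H](O)[C@@H](c1ccc(OCOC)cc1)O2 | intermediate
20 | (2R,3R)-6-[(2E)-3,7-dimethylocta-2,6-dien-1-yl]-3-hydroxy-5-methoxy-7-(methoxymethoxy)-2-[4-(methoxymethoxy)phenyl]-2,3-dihydro-4H-chromen-4-one | COc1c(C/C=C(\C)CCC=C(C)C)c(OCOC)cc2c1C(=O)[C@H](O)[C@@H](c1ccc(OCOC)cc1)O2 | intermediate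
21 | (2R,3R)-6-[(2E)-3,7-dimethylocta-2,6-dien-1-yl]-3,7-dihydroxy-2-(4-hydroxyphenyl)-5-methoxy-2,3-dihydro-4H-chromen-4-one | COc1c(C/C=C(\C)CCC=C(C)C)c(O)cc2c1C(=O)[C@H](O)[C@@H](c1ccc(O)cc1)O2 | target

Total step count: 14.
Longest linear sequence: 10 steps (steps 1–5, then 10–14); the dienophile branch (steps 6–9) joins at step 10.

Steps most likely to fail

Step 10. The cycloaddition may stall after ionisation, because the electron-rich methide is a weak electrophile and the enol acetate only a modest nucleophile. Facial selectivity may be eroded by an unbound background pathway, or the trans relationship lost through a long-lived benzylic cation. The fallback uses known chalcone chemistry, sets out from 7 (with 14 as partner) and rejoins at 20. The acetal of 7 is hydrolysed (PPTS, wet acetone) to 3-[(2E)-3,7-dimethylocta-2,6-dien-1-yl]-2-methoxy-4-(methoxymethoxy)-6-[(triisopropylsilyl)oxy]benzaldehyde F1. Rhodium-catalysed 1,2-addition of 14 (Rh(acac)(CO)2, dppf, DME–H2O, 80 °C) gives the racemic allylic alcohol (2E)-1-{3-[(2E)-3,7-dimethylocta-2,6-dien-1-yl]-2-methoxy-4-(methoxymethoxy)-6-[(triisopropylsilyl)oxy]phenyl}-3-[4-(methoxymethoxy)phenyl]prop-2-en-1-ol F2. MnO2 oxidises it to the chalcone (2E)-1-{3-[(2E)-3,7-dimethylocta-2,6-dien-1-yl]-2-methoxy-4-(methoxymethoxy)-6-[(triisopropylsilyl)oxy]phenyl}-3-[4-(methoxymethoxy)phenyl]prop-2-en-1-one F3. Juliá–Colonna epoxidation (poly-L-leucine, urea–H2O2, DBU, THF) is nucleophilic and so spares the geranyl alkenes; it should give {3-[(2E)-3,7-dimethylocta-2,6-dien-1-yl]-2-methoxy-4-(methoxymethoxy)-6-[(triisopropylsilyl)oxy]phenyl}{(2R,3S)-3-[4-(methoxymethoxy)phenyl]oxiran-2-yl}methanone F4. Fluoride buffered with acetic acid frees the phenol to give {3-[(2E)-3,7-dimethylocta-2,6-dien-1-yl]-6-hydroxy-2-methoxy-4-(methoxymethoxy)phenyl}{(2R,3S)-3-[4-(methoxymethoxy)phenyl]oxiran-2-yl}methanone F5. Mild acid (PPTS, CH2Cl2) should then induce 6-endo attack of the phenol at the 4-alkoxybenzylic epoxide carbon with inversion, giving the (2R,3R) ketol 20.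

Step 13. Oxidation may not stop cleanly at the ketol: the C3 hydroxyl may also be oxidised, the C3–C4 bond of the diol may be cleaved on the MnO2 surface, or dehydrogenation towards the flavonol may set in. The fallback sets out from 18 and rejoins at 20. The C3 hydroxyl is silylated (TBSCl, imidazole, DMF) to tert-butyl{[(2R,3S,4R)-6-[(2E)-3,7-dimethylocta-2,6-dien-1-yl]-4,5-dimethoxy-7-(methoxymethoxy)-2-[4-(methoxymethoxy)phenyl]-3,4-dihydro-2H-chromen-3-yl]oxy}dimethylsilane F6. The C4 ether is solvolysed as in step 12 to (2R,3S)-3-[(tert-butyldimethylsilyl)oxy]-6-[(2E)-3,7-dimethylocta-2,6-dien-1-yl]-5-methoxy-7-(methoxymethoxy)-2-[4-(methoxymethoxy)phenyl]-3,4-dihydro-2H-chromen-4-ol F7 (C4 epimers). The now single free alcohol is oxidised with Dess–Martin periodinane to (2R,3R)-3-[(tert-butyldimethylsilyl)oxy]-6-[(2E)-3,7-dimethylocta-2,6-dien-1-yl]-5-methoxy-7-(methoxymethoxy)-2-[4-(methoxymethoxy)phenyl]-2,3-dihydro-4H-chromen-4-one F8. HF·pyridine in THF removes the silyl group to give 20.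

Step 14. During MOM cleavage the liberated 7-OH, or methanol, may add to the geranyl alkenes under protic acid, giving cyclised or solvent-added material. The fallback avoids free protic acid, sets out from 20 and rejoins at 21. Buffered silyl transfer (TESOTf, 2,2'-bipyridyl, CH2Cl2, 0 °C) converts both aryl MOM ethers into aryl silyl ethers and silylates the C3 hydroxyl, giving (2R,3R)-6-[(2E)-3,7-dimethylocta-2,6-dien-1-yl]-5-methoxy-3,7-bis[(triethylsilyl)oxy]-2-{4-[(triethylsilyl)oxy]phenyl}-2,3-dihydro-4H-chromen-4-one F9. HF·pyridine buffered with pyridine in THF at 0 °C then releases 21.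

Further compounds
F1 | step 10 | 3-[(2E)-3,7-dimethylocta-2,6-dien-1-yl]-2-methoxy-4-(methoxymethoxy)-6-[(triisopropylsilyl)oxy]benzaldehyde | COc1c(C/C=C(\C)CCC=C(C)C)c(OCOC)cc(O[Si](C(C)C)(C(C)C)C(C)C)c1C=O
F2 | step 10 | (2E)-1-{3-[(2E)-3,7-dimethylocta-2,6-dien-1-yl]-2-methoxy-4-(methoxymethoxy)-6-[(triisopropylsilyl)oxy]phenyl}-3-[4-(methoxymethoxy)phenyl]prop-2-en-1-ol (racemic) | COc1c(C/C=C(\C)CCC=C(C)C)c(OCOC)cc(O[Si](C(C)C)(C(C)C)C(C)C)c1C(O)/C=C/c1ccc(OCOC)cc1
F3 | step 10 | (2E)-1-{3-[(2E)-3,7-dimethylocta-2,6-dien-1-yl]-2-methoxy-4-(methoxymethoxy)-6-[(triisopropylsilyl)oxy]phenyl}-3-[4-(methoxymethoxy)phenyl]prop-2-en-1-one | COc1c(C/C=C(\C)CCC=C(C)C)c(OCOC)cc(O[Si](C(C)C)(C(C)C)C(C)C)c1C(=O)/C=C/c1ccc(OCOC)cc1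
F4 | step 10 | {3-[(2E)-3,7-dimethylocta-2,6-dien-1-yl]-2-methoxy-4-(methoxymethoxy)-6-[(triisopropylsilyl)oxy]phenyl}{(2R,3S)-3-[4-(methoxymethoxy)phenyl]oxiran-2-yl}methanone | COc1c(C/C=C(\C)CCC=C(C)C)c(OCOC)cc(O[Si](C(C)C)(C(C)C)C(C)C)c1C(=O)[C@@H]1O[C@H]1c1ccc(OCOC)cc1
F5 | step 10 | {3-[(2E)-3,7-dimethylocta-2,6-dien-1-yl]-6-hydroxy-2-methoxy-4-(methoxymethoxy)phenyl}{(2R,3S)-3-[4-(methoxymethoxy)phenyl]oxiran-2-yl}methanone | COc1c(C/C=C(\C)CCC=C(C)C)c(OCOC)cc(O)c1C(=O)[C@@H]1O[C@H]1c1ccc(OCOC)cc1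
F6 | step 13 | tert-butyl{[(2R,3S,4R)-6-[(2E)-3,7-dimethylocta-2,6-dien-1-yl]-4,5-dimethoxy-7-(methoxymethoxy)-2-[4-(methoxymethoxy)phenyl]-3,4-dihydro-2H-chromen-3-yl]oxy}dimethylsilane | COc1c(C/C=C(\C)CCC=C(C)C)c(OCOC)cc2c1[C@@H](OC)[C@H](O[Si](C)(C)C(C)(C)C)[C@@H](c1ccc(OCOC)cc1)O2
F7 | step 13 | (2R,3S)-3-[(tert-butyldimethylsilyl)oxy]-6-[(2E)-3,7-dimethylocta-2,6-dien-1-yl]-5-methoxy-7-(methoxymethoxy)-2-[4-(methoxymethoxy)phenyl]-3,4-dihydro-2H-chromen-4-ol (C4 epimers) | COc1c(C/C=C(\C)CCC=C(C)C)c(OCOC)cc2c1C(O)[C@H](O[Si](C)(C)C(C)(C)C)[C@@H](c1ccc(OCOC)cc1)O2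
F8 | step 13 | (2R,3R)-3-[(tert-butyldimethylsilyl)oxy]-6-[(2E)-3,7-dimethylocta-2,6-dien-1-yl]-5-methoxy-7-(methoxymethoxy)-2-[4-(methoxymethoxy)phenyl]-2,3-dihydro-4H-chromen-4-one | COc1c(C/C=C(\C)CCC=C(C)C)c(OCOC)cc2c1C(=O)[C@H](O[Si](C)(C)C(C)(C)C)[C@@H](c1ccc(OCOC)cc1)O2
F9 | step 14 | (2R,3R)-6-[(2E)-3,7-dimethylocta-2,6-dien-1-yl]-5-methoxy-3,7-bis[(triethylsilyl)oxy]-2-{4-[(triethylsilyl)oxy]phenyl}-2,3-dihydro-4H-chromen-4-one | COc1c(C/C=C(\C)CCC=C(C)C)c(O[Si](CC)(CC)CC)cc2c1C(=O)[C@H](O[Si](CC)(CC)CC)[C@@H](c1ccc(O[Si](CC)(CC)CC)cc1)O2
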